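**Retrosynthetic overview**
- The target is cut at the benzylidene C=C: a (Z)-selective vinylogous aldol condensation joins a 3-aryltetronic acid (fragment A) to an epoxy benzaldehyde (fragment B); both phenols travel as allyl ethers and are freed last.
- Fragment A: the tetronic acid ring comes from a tandem transesterification/Dieckmann reaction of a chroman-6-ylacetate with methyl glycolate. The pyran ring comes from an oxa-6π electrocyclisation of an o-quinone methide (methyl 2,4-dihydroxyphenylacetate + prenal), followed by hydrogenation.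
- Fragment B: the oxirane is closed with inversion from an (S)-hydroxy mesylate; the diol comes from copper-catalysed opening of purchased methyl (S)-glycidate by an aryl Grignard reagent, then MeMgBr addition.
- Ring order: pyran ring → tetronic acid ring → oxirane ring → union; both benzene rings are bought.

Assumption: the SMILES is read as the (Z)-benzylidene isomer with an (R)-configured oxirane CH; methyl (S)-glycidate (D-serine-derived, commercial) supplies that centre.

**Step 1**
Reactants: 1 methyl 2-(2,4-dihydroxyphenyl)acetate; 2 prenal (3-methylbut-2-enal)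
Product: 4 methyl 2-(7-hydroxy-2,2-dimethyl-2H-chromen-6-yl)acetate, via o-quinone methide 3 (not isolated)
Conditions: 2 (1.2 equiv), ethylenediammonium diacetate (10 mol %), toluene, reflux
Reagents that add atoms: prenal (2), CC(C)=CC=O
Why: Amine-catalysed Knoevenagel-type C-alkylation at the unhindered ring carbon para to the 2-OH and loss of water give o-quinone methide 3, whose oxa-6π electrocyclisation closes the 2,2-dimethyl-2H-pyran ring (formal [3+3] chromene annulation); no stereocentre is formed.

**Step 2**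
Reactants: 4 methyl 2-(7-hydroxy-2,2-dimethyl-2H-chromen-6-yl)acetate
Product: 5 methyl 2-(7-hydroxy-2,2-dimethylchroman-6-yl)acetate
Conditions: H2 (1 atm), 10% Pd/C, EtOAc, rt
Reagents that add atoms: none
Why: Heterogeneous catalytic hydrogenation saturates the styrene-type C3=C4 bond of the chromene and leaves the arene, phenol and ester untouched.

**Step 3**
Reactants: 5 methyl 2-(7-hydroxy-2,2-dimethylchroman-6-yl)acetate; 6 allyl bromide
Product: 7 methyl 2-[7-(allyloxy)-2,2-dimethylchroman-6-yl]acetate
Conditions: 6 (1.3 equiv), K2CO3 (2 equiv), DMF, rt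
Reagents that add atoms: allyl bromide (6), C=CCBr
Why: Williamson ether synthesis masks the ortho-phenol, which would otherwise lactonise onto the ester under the strong base of the next step, as an allyl ether that can be removed later under near-neutral conditions.

**Step 4**
Reactants: 7 methyl 2-[7-(allyloxy)-2,2-dimethylchroman-6-yl]acetate; 8 methyl glycolate
Product: 10 3-[7-(allyloxy)-2,2-dimethylchroman-6-yl]-4-hydroxyfuran-2(5H)-one, via glycolate ester 9 (not isolated)
Conditions: 8 (1.3 equiv), KOtBu (2.3 equiv), DMF, 0 °C → rt; then 1 M HCl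
Reagents that add atoms: methyl glycolate (8), COC(=O)CO
Why: Tandem transesterification/Dieckmann condensation: the glycolate alkoxide exchanges onto the arylacetate and the benzylic ester enolate then closes onto the glycolate ester, the stable tetronate anion driving the sequence.

**Step 5**
Reactants: 11 4-hydroxy-3-iodobenzaldehyde; 6 allyl bromide
Product: 12 4-(allyloxy)-3-iodobenzaldehyde
Conditions: 6 (1.2 equiv), K2CO3 (1.5 equiv), DMF, rt
Reagents that add atoms: allyl bromide (6), C=CCBr
Why: Williamson ether synthesis on the acidic para-formyl phenol protects it for the organometallic and epoxide-forming steps.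

**Step 6**
Reactants: 12 4-(allyloxy)-3-iodobenzaldehyde; 13 trimethyl orthoformate
Product: 14 1-(allyloxy)-4-(dimethoxymethyl)-2-iodobenzene
Conditions: HC(OMe)3 (3 equiv), p-TsOH·H2O (1 mol %), MeOH, rt; Et3N quench
Reagents that add atoms: trimethyl orthoformate (13), COC(OC)OC
Why: Acid-catalysed acetalisation with the orthoformate as water scavenger masks the aldehyde so that the aryl iodide can be turned into a Grignard reagent.

**Step 7**
Reactants: 14 1-(allyloxy)-4-(dimethoxymethyl)-2-iodobenzene; 15 methyl (S)-glycidate; 16 methylmagnesium bromide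
Product: 20 4-(allyloxy)-3-[(2S)-2,3-dihydroxy-3-methylbutyl]benzaldehyde, via arylmagnesium chloride 17 (not isolated), via hydroxy ester 18 (not isolated), via diol acetal 19 (not isolated)
Conditions: iPrMgCl·LiCl (1.05 equiv), THF, −20 °C, 1 h; CuI (10 mol %), 15 (1.1 equiv), −40 → −20 °C; MeMgBr (4 equiv), −20 → 0 °C; 1 M HCl, THF, rt, 30 min
Reagents that add atoms: methyl (S)-glycidate (15), COC(=O)[C@@H]1CO1; methylmagnesium bromide (16), C[Mg]Br; water, O
Why: Iodine–magnesium exchange gives 17, which under copper catalysis opens the glycidate by SN2 attack at the terminal CH2 so that the purchased (S) centre is carried unchanged into 18; double Grignard addition to the ester then builds the tertiary carbinol and the acidic work-up hydrolyses the acetal.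

**Step 8**
Reactants: 20 4-(allyloxy)-3-[(2S)-2,3-dihydroxy-3-methylbutyl]benzaldehyde
Product: 22 4-(allyloxy)-3-{[(2R)-3,3-dimethyloxiran-2-yl]methyl}benzaldehyde, via hydroxy mesylate 21 (not isolated)
Conditions: MsCl (1.1 equiv), Et3N (2 equiv), CH2Cl2, −10 °C; then K2CO3 (3 equiv), MeOH, 0 °C → rt
Reagents that add atoms: none
Why: Selective mesylation of the secondary hydroxyl followed by intramolecular Williamson (SN2) displacement by the tertiary alkoxide closes the oxirane with inversion, turning the (S)-carbinol carbon into the (R)-epoxide carbon of the target.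

**Step 9**
Reactants: 10 3-[7-(allyloxy)-2,2-dimethylchroman-6-yl]-4-hydroxyfuran-2(5H)-one; 22 4-(allyloxy)-3-{[(2R)-3,3-dimethyloxiran-2-yl]methyl}benzaldehyde
Product: 24 (5Z)-3-[7-(allyloxy)-2,2-dimethylchroman-6-yl]-5-(4-(allyloxy)-3-{[(2R)-3,3-dimethyloxiran-2-yl]methyl}benzylidene)-4-hydroxyfuran-2(5H)-one, via aldol adduct 23 (not isolated)
Conditions: DBU (3 equiv), MeCN, rt → 60 °C; cold citric acid buffer (pH 4) work-up
Reagents that add atoms: none
Why: Vinylogous aldol condensation: the tetronate dianion adds through C5 to the aldehyde and E1cB dehydration under thermodynamic control gives the (Z)-benzylidene isomer (aryl syn to the ring oxygen, away from the C4–OH), while the epoxide centre is not touched.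

**Step 10**
Reactants: 24 (5Z)-3-[7-(allyloxy)-2,2-dimethylchroman-6-yl]-5-(4-(allyloxy)-3-{[(2R)-3,3-dimethyloxiran-2-yl]methyl}benzylidene)-4-hydroxyfuran-2(5H)-one
Product: 25 (5Z)-5-(3-{[(2R)-3,3-dimethyloxiran-2-yl]methyl}-4-hydroxybenzylidene)-4-hydroxy-3-(7-hydroxy-2,2-dimethylchroman-6-yl)furan-2(5H)-one (CNP0384423.1)
Conditions: Pd(PPh3)4 (5 mol %), morpholine (6 equiv), THF, rt; cold NaH2PO4 buffer work-up, brief acidification to pH 3 and immediate extraction
Reagents that add atoms: none
Why: Tsuji–Trost-type deallylation: zerovalent palladium ionises both aryl allyl ethers to π-allyl complexes that morpholine traps, freeing the phenols under near-neutral conditions that spare the acid- and base-sensitive epoxide, the (Z)-alkene and the stereocentre.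

**Compound list**
1 | methyl 2-(2,4-dihydroxyphenyl)acetate | COC(=O)Cc1ccc(O)cc1O | starting material
2 | prenal (3-methylbut-2-enal) | CC(C)=CC=O | starting material
3 | o-quinone methide, methyl 2-[6-hydroxy-3-(3-methylbut-2-en-1-ylidene)-4-oxocyclohexa-1,5-dien-1-yl]acetate (not isolated) | COC(=O)CC1=CC(=CC=C(C)C)C(=O)C=C1O | intermediate
4 | methyl 2-(7-hydroxy-2,2-dimethyl-2H-chromen-6-yl)acetate | COC(=O)Cc1cc2C=CC(C)(C)Oc2cc1O | intermediate
5 | methyl 2-(7-hydroxy-2,2-dimethylchroman-6-yl)acetate | COC(=O)Cc1cc2CCC(C)(C)Oc2cc1O | intermediate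
6 | allyl bromide | C=CCBr | starting material
7 | methyl 2-[7-(allyloxy)-2,2-dimethylchroman-6-yl]acetate | COC(=O)Cc1cc2CCC(C)(C)Oc2cc1OCC=C | intermediate
8 | methyl glycolate | COC(=O)CO | starting material
9 | glycolate ester, 2-methoxy-2-oxoethyl 2-[7-(allyloxy)-2,2-dimethylchroman-6-yl]acetate (not isolated) | COC(=O)COC(=O)Cc1cc2CCC(C)(C)Oc2cc1OCC=C | intermediate
10 | 3-[7-(allyloxy)-2,2-dimethylchroman-6-yl]-4-hydroxyfuran-2(5H)-one | O=C1OCC(O)=C1c1cc2CCC(C)(C)Oc2cc1OCC=C | intermediate
11 | 4-hydroxy-3-iodobenzaldehyde | O=Cc1ccc(O)c(I)c1 | starting material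
12 | 4-(allyloxy)-3-iodobenzaldehyde | O=Cc1ccc(OCC=C)c(I)c1 | intermediate
13 | trimethyl orthoformate | COC(OC)OC | starting material
14 | 1-(allyloxy)-4-(dimethoxymethyl)-2-iodobenzene | COC(OC)c1ccc(OCC=C)c(I)c1 | intermediate
15 | methyl (S)-glycidate, methyl (2S)-oxirane-2-carboxylate | COC(=O)[C@@H]1CO1 | starting material
16 | methylmagnesium bromide | C[Mg]Br | starting material
17 | arylmagnesium chloride, [2-(allyloxy)-5-(dimethoxymethyl)phenyl]magnesium chloride as its LiCl complex (not isolated) | C=CCOc1ccc(C(OC)OC)cc1[Mg]Cl | intermediate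
18 | hydroxy ester, methyl (2S)-3-[2-(allyloxy)-5-(dimethoxymethyl)phenyl]-2-hydroxypropanoate, present as its magnesium alkoxide (not isolated) | COC(=O)[C@@H](O)Cc1cc(C(OC)OC)ccc1OCC=C | intermediate
19 | diol acetal, (2S)-1-[2-(allyloxy)-5-(dimethoxymethyl)phenyl]-3-methylbutane-2,3-diol, present as its magnesium dialkoxide (not isolated) | CC(C)(O)[C@@H](O)Cc1cc(C(OC)OC)ccc1OCC=C | intermediate
20 | 4-(allyloxy)-3-[(2S)-2,3-dihydroxy-3-methylbutyl]benzaldehyde | CC(C)(O)[C@@H](O)Cc1cc(C=O)ccc1OCC=C | intermediate
21 | hydroxy mesylate, (2S)-1-[2-(allyloxy)-5-formylphenyl]-3-hydroxy-3-methylbutan-2-yl methanesulfonate (not isolated) | CC(C)(O)[C@@H](OS(C)(=O)=O)Cc1cc(C=O)ccc1OCC=C | intermediate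
22 | 4-(allyloxy)-3-{[(2R)-3,3-dimethyloxiran-2-yl]methyl}benzaldehyde | O=Cc1ccc(OCC=C)c(C[C@H]2OC2(C)C)c1 | intermediate
23 | aldol adduct, 3-[7-(allyloxy)-2,2-dimethylchroman-6-yl]-5-[(4-(allyloxy)-3-{[(2R)-3,3-dimethyloxiran-2-yl]methyl}phenyl)(hydroxy)methyl]-4-hydroxyfuran-2(5H)-one, diastereomer mixture at the two new carbons (not isolated) | CC1(C)CCc2cc(C3=C(O)C(C(O)c4ccc(OCC=C)c(C[C@H]5OC5(C)C)c4)OC3=O)c(OCC=C)cc2O1 | intermediate
24 | (5Z)-3-[7-(allyloxy)-2,2-dimethylchroman-6-yl]-5-(4-(allyloxy)-3-{[(2R)-3,3-dimethyloxiran-2-yl]methyl}benzylidene)-4-hydroxyfuran-2(5H)-one | CC1(C)CCc2cc(C3=C(O)/C(=C/c4ccc(OCC=C)c(C[C@H]5OC5(C)C)c4)OC3=O)c(OCC=C)cc2O1 | intermediate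
25 | (5Z)-5-(3-{[(2R)-3,3-dimethyloxiran-2-yl]methyl}-4-hydroxybenzylidene)-4-hydroxy-3-(7-hydroxy-2,2-dimethylchroman-6-yl)furan-2(5H)-one | CC1(C)CCc2cc(C3=C(O)/C(=C/c4ccc(O)c(C[C@H]5OC5(C)C)c4)OC3=O)c(O)cc2O1 | target

**Step count and risks**
Total steps: 10 (steps 1–4 fragment A, steps 5–8 fragment B, steps 9–10 union and deprotection).
Longest linear sequence: 6 steps (1, 2, 3, 4, 9, 10; equally 5, 6, 7, 8, 9, 10).

Risk 1 (step 1): the condensation may also attack the ring carbon flanked by both oxygens, giving the angular chromene, or annulate a second time on the remaining phenol. The fallback sets out from 1 and comes back at 4. The unhindered 4-hydroxyl of 1 is O-alkylated with 3-chloro-3-methylbut-1-yne (CuCl2·2H2O cat., DBU, MeCN, 0 °C) to give methyl 2-[2-hydroxy-4-(2-methylbut-3-yn-2-yloxy)phenyl]acetate F1. Heating F1 in o-xylene at 140 °C triggers an aromatic propargyl Claisen rearrangement onto the less hindered ortho carbon, a 1,5-hydrogen shift and oxa-6π electrocyclisation, which delivers chromene 4.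

Risk 2 (step 7): four events run in one flask; 17 may attack the ester of 15 before the epoxide, and the allyl ether may suffer copper-catalysed substitution once excess MeMgBr is present. The fallback sets out from 15 and comes back at 20 by inverting the order of the two C–C bond formations. MeMgBr 16 (2.1 equiv, THF, −78 °C) is added to 15 to give 2-[(2S)-oxiran-2-yl]propan-2-ol F2. The crude carbinol is silylated (Et3SiCl, imidazole, DMAP, DMF) to triethyl({2-[(2S)-oxiran-2-yl]propan-2-yl}oxy)silane F3. Arylmagnesium chloride 17 (made from 14 by the same iodine–magnesium exchange) opens F3 at its CH2 terminus (CuI 10 mol %, THF, −30 → 0 °C) to give (2S)-1-[2-(allyloxy)-5-(dimethoxymethyl)phenyl]-3-methyl-3-(triethylsilyloxy)butan-2-ol F4. Stirring F4 with 1 M HCl in THF removes the silyl ether and the acetal and returns diol aldehyde 20 with the same (S) centre.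

Risk 3 (step 9): the DBU condensation may stall at the aldol stage, give E/Z mixtures, or damage the epoxide on prolonged heating.

**Further compounds**
F1 | step 1 | methyl 2-[2-hydroxy-4-(2-methylbut-3-yn-2-yloxy)phenyl]acetate | COC(=O)Cc1ccc(OC(C)(C)C#C)cc1O
F2 | step 7 | 2-[(2S)-oxiran-2-yl]propan-2-ol | CC(C)(O)[C@@H]1CO1
F3 | step 7 | triethyl({2-[(2S)-oxiran-2-yl]propan-2-yl}oxy)silane | CC[Si](CC)(CC)OC(C)(C)[C@@H]1CO1
F4 | step 7 | (2S)-1-[2-(allyloxy)-5-(dimethoxymethyl)phenyl]-3-methyl-3-(triethylsilyloxy)butan-2-ol | CC[Si](CC)(CC)OC(C)(C)[C@@H](O)Cc1cc(C(OC)OC)ccc1OCC=C
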